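**Plan**

- Retrosynthesis (germacrane numbering, C1–C10 ring, C11–C13 lactone carbons, C14 on C10, C15 on C4): open the lactone at O6–C12 and the angelate at O8–acyl, and trace the C1 carbonyl back to a C1–SO2Ph group. Then cut C1–C10 while re-joining C3–C8, which turns the oxa-bridged cyclodecadiene into a cis-fused 2-methyl-dihydrofuran on a cyclohexene.
- The bicycle is cut at O–C10 (alkynol cyclisation), at C3–O and C6–O (both from one O2), at C2–C3 (Heck) and at C8–C9 (enolate alkylation), which leads to (S)-carvone.
- Enabling feature: C3–C8 with C15 and C11–C13 are the carvone ring with its methyl and isopropenyl group. The C1–C10 bond and the C2=C3 enol ether of the bridged furanone are what a [3,3] shift across C3–C8 leaves behind.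
- Forward order of rings: carvone ring (steps 1–10), cis-fused dihydrofuran (step 11), then step 12 opens the six-membered ring into the ten-membered carbocycle while closing the new dihydrofuran; the furanone carbonyl (step 14) and the γ-lactone (step 17) follow.
- Stereochemistry: C7 from (S)-carvone; quaternary C8 by alkylation anti to the isopropenyl group; C11 by hydroboration anti to C8; C3 and C6 by O2 addition anti to the C7/C8 top-face groups; C10 by transfer across the ring fusion in step 12; the C8 carbinol by hydride attack anti to the C7 side chain.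
- The vinyl terminus C1 carries a phenylsulfonyl group: it stabilises the anion of step 12 and is later exchanged for the C1 carbonyl.

Key step: step 12

Remark on numbering: target numbering is used for all intermediates; in carvone C3 is the carbonyl carbon, C4=C5 the alkene, C7 the carbon bearing the isopropenyl group and C8 the α′-carbon.
Remark: enolates, alkoxides and carbanions made by deprotonation are treated as reactive forms of the numbered compounds and carry no numbers of their own.
Remark: the 11-methyl configuration made in step 4 is also the more stable one (pseudo-equatorial, trans to C8) in the final trans-fused lactone.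

**Route**

Step 1
Reactants: 1 (S)-(+)-carvone
Product: 2 (5R,6R)-6-hydroxycarvone (C8–OH trans to the isopropenyl group)
Conditions: LDA, THF, −78 °C; 2-(phenylsulfonyl)-3-phenyloxaziridine, −78 °C; aq. NH4Cl
Reagents that add atoms: 2-(phenylsulfonyl)-3-phenyloxaziridine, O=S(=O)(N1OC1c1ccccc1)c1ccccc1
Why: Kinetic deprotonation of the enone takes place at the α′-methylene and the lithium enolate is hydroxylated by the N-sulfonyloxaziridine (Davis oxidation), mainly anti to the isopropenyl group; the configuration of this carbinol is of no consequence because C8 passes through an enolate again in step 3.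

Step 2
Reactants: 2 (5R,6R)-6-hydroxycarvone
Product: 3 triethylsilyl ether of 2
Conditions: Et3SiCl, imidazole, DMF, 0 °C to rt
Reagents that add atoms: chlorotriethylsilane, CC[Si](Cl)(CC)CC
Why: Standard silylation of a secondary alcohol; the triethylsilyl ether tolerates the enolate and palladium steps and is removable by fluoride in step 9.

Step 3
Reactants: 3 triethylsilyl ether of 2; 4 3-bromo-1-(trimethylsilyl)prop-1-yne
Product: 5 C8-quaternary enone (C8: OSiEt3 cis and CH2C≡C–SiMe3 trans to the isopropenyl group)
Conditions: LDA, THF, −78 °C; HMPA; 4, −78 to −40 °C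
Reagents that add atoms: none
Why: Enolate alkylation: the tetrasubstituted α-silyloxy enolate is alkylated on the face anti to the neighbouring isopropenyl group (the usual trans outcome for carvone enolates), which fixes the quaternary centre C8 with its oxygen cis to the C7 substituent; the low temperature keeps O-to-O silyl transfer in the enolate slow and the silylated alkyne avoids an acidic C–H in steps 6 and 7.

Step 4
Reactants: 5 C8-quaternary enone
Product: 7 primary alcohol (C12–OH; C11 S), via alkylborane 6 (not isolated)
Conditions: 9-BBN (1.3 equiv), THF, 0 °C to rt; NaBO3·4H2O, THF/H2O, rt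
Reagents that add atoms: 9-borabicyclo[3.3.1]nonane, B1C2CCCC1CCC2 (boron framework of 6 only); sodium perborate, [Na+].[Na+].O[B-]1(O)OO[B-](O)(O)OO1 (oxygen of 7)
Why: Hydroboration–oxidation: the bulky dialkylborane should add to the 1,1-disubstituted alkene much faster than it reduces the hindered enone carbonyl or attacks the silylalkyne, and with the allylic C7–H lying in the alkene plane boron approaches anti to the quaternary C8, which sets C11 as drawn; perborate replaces alkaline peroxide to spare the enone.

Step 5
Reactants: 7 primary alcohol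
Product: 8 C12 tert-butyldimethylsilyl ether
Conditions: TBSCl, imidazole, DMF, rt
Reagents that add atoms: tert-butyldimethylsilyl chloride, CC(C)(C)[Si](C)(C)Cl
Why: Routine silylation of the primary alcohol, needed because step 6 uses a strong base and a triflating agent.

Step 6
Reactants: 8 C12 tert-butyldimethylsilyl ether
Product: 9 cyclohexa-1,3-dienyl triflate (C3–OTf, C3=C4, C5=C6)
Conditions: KHMDS, THF, −78 °C; PhNTf2, −78 to 0 °C
Reagents that add atoms: N-phenylbis(trifluoromethanesulfonimide), FC(F)(F)S(=O)(=O)N(c1ccccc1)S(=O)(=O)C(F)(F)F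
Why: Enol triflate formation: with C8 quaternary the only enolisable position is the γ-methylene C6, so deprotonation gives the extended dienolate, which is trapped on oxygen.

Step 7
Reactants: 9 cyclohexa-1,3-dienyl triflate; 10 phenyl vinyl sulfone
Product: 11 (E)-sulfonyl triene (C3–CH=CH–SO2Ph)
Conditions: Pd(OAc)2 (5 mol %), PPh3 (10 mol %), Et3N, DMF, 70 °C
Reagents that add atoms: none
Why: Heck coupling of an alkenyl triflate with an electron-poor terminal alkene; syn insertion and β-hydride elimination give the E-alkenyl sulfone and attach C2 and C1 to C3.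

Step 8
Reactants: 11 (E)-sulfonyl triene
Product: 13 cis-1,4-diol (C3–OH and C6–OH on the face opposite to the C7 side chain), via endoperoxide 12 (not isolated)
Conditions: O2, visible light, tetraphenylporphyrin (cat.), CH2Cl2, −20 °C; then Zn, AcOH, CH2Cl2, 0 °C
Reagents that add atoms: dioxygen, O=O
Why: [4+2] cycloaddition of singlet oxygen to the s-cis-locked ring diene C3=C4–C5=C6 and reduction of the O–O bond: both oxygens arrive on the diene face anti to the C7 side chain and the C8 silyloxy group, which sets C3 (oxygen trans to O8 and cis to the propargyl arm) and C6 (oxygen trans to the side chain) at once and returns the C4=C5 alkene.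

Step 9
Reactants: 13 cis-1,4-diol
Product: 14 tetraol with terminal alkyne
Conditions: TBAF (4.5 equiv), THF, 0 °C to rt; aq. NH4Cl
Reagents that add atoms: none
Why: Fluoride-mediated desilylation removes the alkynyl trimethylsilyl group and both silyl ethers in one operation, which frees the tertiary C8 hydroxyl without any need to tell silyl ethers apart.

Step 10
Reactants: 14 tetraol
Product: 15 bis-silyl ether (C12–OTBS and C6–OTBS; tertiary C3–OH and C8–OH free)
Conditions: TBSCl (2.3 equiv), imidazole, DMF, 0 °C to rt
Reagents that add atoms: tert-butyldimethylsilyl chloride, CC(C)(C)[Si](C)(C)Cl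
Why: Sterically controlled silylation: the primary and the secondary allylic hydroxyl react, the two tertiary hydroxyls do not.

Step 11
Reactants: 15 bis-silyl ether
Product: 17 rearrangement precursor (cis-fused 2-methyl-dihydrofuran; C3 alkenyl sulfone and C8–OH cis), via exocyclic enol ether 16 (not isolated)
Conditions: Ph3PAuNTf2 (3 mol %), CH2Cl2, 4 Å MS, 0 °C to rt; then PPTS (2 mol %), rt; Et3N quench
Reagents that add atoms: none
Why: Gold(I)-catalysed 5-exo-dig hydroalkoxylation: only the C3 hydroxyl, cis to the propargyl arm, can reach the internal alkyne carbon C10 (the C8 hydroxyl would need a 4-exo or an anti-Markovnikov 5-endo closure), and trace acid then moves the exocyclic double bond into the ring to the more substituted enol ether; the product is acid-labile and is handled buffered.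

Step 12
Reactants: 17 rearrangement precursor
Product: 18 oxa-bridged cyclodecadienone (C8 ketone, C1–SO2Ph, C2=C3 enol ether, Z-C4=C5)
Conditions: KHMDS (1.1 equiv), 18-crown-6 (1.2 equiv), THF, −78 to −20 °C; AcOH, −78 °C
Reagents that add atoms: none
Why: Proposed new method: deprotonation of the tertiary C8 hydroxyl gives a potassium alkoxide that drives a charge-accelerated [3,3] shift of the 1,5-diene C1=C2–C3–C8–C9=C10 (C1–C10 formed, C3–C8 broken) to a C8 enolate, which is protonated internally by the acidic C1–H next to the sulfone; since the ring oxygen ties C3 to C10, the boat-like array has the shape of a 7-oxanorbornane and is poorly aligned for a synchronous shift, so the event should be cleavage-led (alkoxide fragmentation to a sulfonyl-stabilised allyl anion, then Michael-type closure), which is why C1 carries the sulfone. The closest known reaction types are the anionic oxy-Cope ring expansion of 1,2-dialkenylcyclohexanols to cyclodecenones and the intramolecular Michael addition of sulfone-stabilised allyl anions. The new dihydrofuran (O, C10, C1, C2, C3) closes by 5-exo-trig attack of C1 on C10, and the ten-membered carbocycle is not closed by a cyclisation but is set free when the shared C3–C8 bond of the cyclohexene breaks (four-atom ring expansion). C10 is set by transfer of chirality from the ring fusion: C1 can reach C10 only on the dihydrofuran face that carries the alkenyl group, and that face is fixed by the cis fusion and by the C8 oxygen being cis to the C7 side chain (steps 3 and 8), while C1 is formed without control and disappears in step 14. The step needs bonding through C1 and not through C5 or C3 of the delocalised anion, and it needs the product enolate not to expel the bridging oxygen by β-elimination; charge localisation at C1 by the sulfone, the five-membered closure, the internal proton transfer, the low temperature and the cold acidic quench are there to secure both.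

Step 13
Reactants: 18 oxa-bridged cyclodecadienone
Product: 19 C8 alcohol (8R; hydroxyl cis to the C7 side chain in the ring projection)
Conditions: NaBH4, MeOH/THF, −40 °C
Reagents that add atoms: none
Why: Hydride reduction of the ketone, with hydride arriving from the ring periphery on the C7–H side; reducing at once also removes the β-alkoxy ketone before any further base is used.

Step 14
Reactants: 19 C8 alcohol
Product: 20 furanone alcohol (C1 ketone; 3(2H)-furanone conjugated with C4=C5)
Conditions: LDA (2.3 equiv), THF, −78 °C; Me3SiOOSiMe3, −78 to −30 °C; aq. NH4Cl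
Reagents that add atoms: bis(trimethylsilyl) peroxide, C[Si](C)(C)OO[Si](C)(C)C
Why: Oxidative desulfonylation: after the alkoxide the α-sulfonyl allylic carbanion forms, is oxygenated at the α-carbon by the silyl peroxide, and the α-silyloxy sulfone collapses with loss of benzenesulfinate to the C1 ketone, which turns the fragile dienol ether into a robust vinylogous ester and removes the uncontrolled C1 centre; ring opening from the C1 anion would be a disfavoured 5-endo β-elimination.

Step 15
Reactants: 20 furanone alcohol; 21 angelic acid
Product: 23 8-O-angelate, via mixed anhydride 22 (not isolated)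
Conditions: 21, 2,4,6-trichlorobenzoyl chloride, Et3N, toluene, rt; then 20, toluene, 75 °C
Reagents that add atoms: 2,4,6-trichlorobenzoyl chloride, O=C(Cl)c1c(Cl)cc(Cl)cc1Cl (aroyl group of 22 only)
Why: Yamaguchi esterification through the mixed anhydride, run without DMAP, a protocol that acylates hindered secondary alcohols at the less hindered angeloyl carbonyl and keeps the Z geometry of the angelate; acylating C8 before C6 and C12 are unmasked also decides which hydroxyl will later lactonise.

Step 16
Reactants: 23 8-O-angelate
Product: 24 diol (C6–OH, C12–OH)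
Conditions: HF·pyridine, pyridine, THF, 0 °C to rt
Reagents that add atoms: none
Why: Buffered HF cleaves both silyl ethers; the furanone, the angelate and the alkenes are stable to it and the mildly acidic medium disfavours acyl migration from O8 to O6.

Step 17
Reactants: 24 diol
Product: 26 target CNP0278264.1, via lactol 25 (not isolated)
Conditions: TEMPO (0.2 equiv), PhI(OAc)2 (3 equiv), CH2Cl2, rt
Reagents that add atoms: none
Why: Oxidative lactonisation of a 1,4-diol: the oxoammonium species oxidises the primary alcohol first, the aldehyde closes onto the C6 hydroxyl and the lactol is oxidised to the γ-lactone; C6, C7 and C11 are not touched and the trans ring fusion follows from the trans C6–O/C7–C11 relationship.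

**Compound list**

1 | (S)-(+)-carvone | CC1=CC[C@H](C(C)=C)CC1=O | starting material
2 | (5R,6R)-6-hydroxycarvone, C8–OH trans to isopropenyl | O=C1[C@H](O)[C@@H](C(C)=C)CC=C1C | intermediate
3 | triethylsilyl ether of 2 | O=C1[C@H](O[Si](CC)(CC)CC)[C@@H](C(C)=C)CC=C1C | intermediate
4 | 3-bromo-1-(trimethylsilyl)prop-1-yne | C[Si](C)(C)C#CCBr | starting material
5 | C8-quaternary enone; OSiEt3 cis, silylpropargyl trans to isopropenyl | O=C1[C@](O[Si](CC)(CC)CC)(CC#C[Si](C)(C)C)[C@@H](C(C)=C)CC=C1C | intermediate
6 | B-alkyl-9-BBN adduct of 5 (boron on C12) | O=C1[C@](O[Si](CC)(CC)CC)(CC#C[Si](C)(C)C)[C@@H]([C@H](C)CB2C3CCCC2CCC3)CC=C1C | intermediate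
7 | primary alcohol, C12–OH, C11 S | O=C1[C@](O[Si](CC)(CC)CC)(CC#C[Si](C)(C)C)[C@@H]([C@H](C)CO)CC=C1C | intermediate
8 | C12–OTBS ether of 7 | O=C1[C@](O[Si](CC)(CC)CC)(CC#C[Si](C)(C)C)[C@@H]([C@H](C)CO[Si](C)(C)C(C)(C)C)CC=C1C | intermediate
9 | cyclohexa-1,3-dienyl triflate (C3–OTf) | FC(F)(F)S(=O)(=O)OC=1[C@](O[Si](CC)(CC)CC)(CC#C[Si](C)(C)C)[C@@H]([C@H](C)CO[Si](C)(C)C(C)(C)C)C=CC=1C | intermediate
10 | phenyl vinyl sulfone | C=CS(=O)(=O)c1ccccc1 | starting material
11 | (E)-sulfonyl triene, C3–CH=CH–SO2Ph | O=S(=O)(c1ccccc1)/C=C/C=2[C@](O[Si](CC)(CC)CC)(CC#C[Si](C)(C)C)[C@@H]([C@H](C)CO[Si](C)(C)C(C)(C)C)C=CC=2C | intermediate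
12 | C3,C6-endoperoxide, O–O bridge anti to the C7 side chain and O8 | O=S(=O)(c1ccccc1)/C=C/[C@]23OO[C@@H]([C@H]([C@H](C)CO[Si](C)(C)C(C)(C)C)[C@@]3(O[Si](CC)(CC)CC)CC#C[Si](C)(C)C)C=C2C | intermediate
13 | cis-1,4-diol, C3–OH and C6–OH trans to the C7 side chain | O=S(=O)(c1ccccc1)/C=C/[C@@]2(O)[C@](O[Si](CC)(CC)CC)(CC#C[Si](C)(C)C)[C@@H]([C@H](C)CO[Si](C)(C)C(C)(C)C)[C@H](O)C=C2C | intermediate
14 | tetraol with terminal alkyne | O=S(=O)(c1ccccc1)/C=C/[C@@]2(O)[C@](O)(CC#C)[C@@H]([C@H](C)CO)[C@H](O)C=C2C | intermediate
15 | C6,C12-bis-TBS ether, tertiary C3–OH and C8–OH free | O=S(=O)(c1ccccc1)/C=C/[C@@]2(O)[C@](O)(CC#C)[C@@H]([C@H](C)CO[Si](C)(C)C(C)(C)C)[C@H](O[Si](C)(C)C(C)(C)C)C=C2C | intermediate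
16 | cis-fused 2-methylenetetrahydrofuran (exocyclic enol ether) | O=S(=O)(c1ccccc1)/C=C/[C@@]23OC(=C)C[C@]2(O)[C@@H]([C@H](C)CO[Si](C)(C)C(C)(C)C)[C@H](O[Si](C)(C)C(C)(C)C)C=C3C | intermediate
17 | rearrangement precursor: cis-fused 2-methyl-dihydrofuran (C9=C10), C3 (E)-2-(phenylsulfonyl)vinyl, C8–OH; (3S,6R,7S,8R,11S) | O=S(=O)(c1ccccc1)/C=C/[C@@]23OC(C)=C[C@]2(O)[C@@H]([C@H](C)CO[Si](C)(C)C(C)(C)C)[C@H](O[Si](C)(C)C(C)(C)C)C=C3C | intermediate
18 | oxa-bridged cyclodecadienone: C8 ketone, C1–SO2Ph (both C1 epimers), 10R | O=C1C[C@@]2(C)OC(=CC2S(=O)(=O)c3ccccc3)/C(C)=C\[C@@H](O[Si](C)(C)C(C)(C)C)[C@@H]1[C@H](C)CO[Si](C)(C)C(C)(C)C | intermediate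
19 | C8 alcohol (8R) of 18 | O[C@@H]1C[C@@]2(C)OC(=CC2S(=O)(=O)c3ccccc3)/C(C)=C\[C@@H](O[Si](C)(C)C(C)(C)C)[C@@H]1[C@H](C)CO[Si](C)(C)C(C)(C)C | intermediate
20 | furanone alcohol (C1 ketone, C8–OH) | O[C@@H]1C[C@@]2(C)OC(=CC2=O)/C(C)=C\[C@@H](O[Si](C)(C)C(C)(C)C)[C@@H]1[C@H](C)CO[Si](C)(C)C(C)(C)C | intermediate
21 | angelic acid, (Z)-2-methylbut-2-enoic acid | C/C=C(/C)C(=O)O | starting material
22 | angelic 2,4,6-trichlorobenzoic anhydride | C/C=C(/C)C(=O)OC(=O)c1c(Cl)cc(Cl)cc1Cl | intermediate
23 | 8-O-angelate, C6,C12-bis-TBS ether | C/C=C(/C)C(=O)O[C@@H]1C[C@@]2(C)OC(=CC2=O)/C(C)=C\[C@@H](O[Si](C)(C)C(C)(C)C)[C@@H]1[C@H](C)CO[Si](C)(C)C(C)(C)C | intermediate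
24 | 8-O-angelate C6,C12-diol | C/C=C(/C)C(=O)O[C@@H]1C[C@@]2(C)OC(=CC2=O)/C(C)=C\[C@@H](O)[C@@H]1[C@H](C)CO | intermediate
25 | C12 lactol (both anomers) | C/C=C(/C)C(=O)O[C@@H]1C[C@@]2(C)OC(=CC2=O)/C(C)=C\[C@H]2OC(O)[C@@H](C)[C@@H]21 | intermediate
26 | CNP0278264.1 (6R,7R,8R,10R,11S) | C/C=C(/C)C(=O)O[C@@H]1C[C@@]2(C)OC(=CC2=O)/C(C)=C\[C@H]2OC(=O)[C@@H](C)[C@@H]21 | target

**Count**

Total steps: 17. Longest linear sequence: 17 steps from (S)-carvone (1); compounds 4, 10 and 21 are used as bought.

**Steps most likely to fail**

Step 12. The alkoxide may fragment without the ring-opened anion re-closing at C10, closure may run through C5, the enolate may expel the bridging oxygen, and fidelity at C10 may be lost if the opened ring relaxes before bond formation. The fallback separates bond cleavage from bond formation and uses two known reactions. It sets out from 17. Fragmentation of a homoallylic alkoxide to a ketone and an allyl anion, a known C–C cleavage, is run on its own with catalytic KOt-Bu in t-BuOH/THF at 0 °C, where the sulfonyl allyl anion is protonated as it forms. This should give the nine-membered keto enol ether F1, in which the vinylogous ester and the allyl sulfone are separate. F1 is then closed by intramolecular Michael addition of the lithiated allyl sulfone to the vinylogous ester (LiHMDS, THF, −78 °C, AcOH quench at −78 °C; a tighter lithium enolate and no crown ether), which comes back to the route at 18.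

Step 14. Oxygen transfer to the delocalised sulfonyl carbanion may be incomplete or may occur at C3 or C5, and the strong base may open the dihydrofuran. The fallback avoids the carbanion: it sets out from 19 and removes the sulfone reductively (Na/Hg, Na2HPO4, MeOH, −20 °C) to give the C1-methylene alcohol F2. The carbonyl is then introduced by allylic C–H oxidation of the cyclic enol ether (Rh2(cap)4 cat., t-BuOOH, CH2Cl2), which comes back to the route at 20.

Step 13. Facial selectivity of hydride delivery to the macrocyclic ketone may be poor or reversed. The fallback sets the C8 configuration by substitution instead of reduction: it sets out from 18, which is reduced with the hydride reagent that favours the 8S alcohol F3. F3 is taken through the conditions of step 14 to the epimeric furanone alcohol F4. Mitsunobu esterification of F4 with angelic acid 21 (PPh3, DIAD, toluene, 0 °C to rt) then installs the ester with inversion and comes back to the route at 23, so step 15 is not needed.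

Further compounds
F1 | step 12 | nine-membered keto enol ether: C8 ketone, Z-C9=C10(Me)–O–C3, exocyclic C3=C2, C1H2–SO2Ph | O=C1/C=C(C)\OC(=CCS(=O)(=O)c2ccccc2)/C(C)=C\[C@@H](O[Si](C)(C)C(C)(C)C)[C@@H]1[C@H](C)CO[Si](C)(C)C(C)(C)C
F2 | step 14 | desulfonylated C8 alcohol (C1 methylene) | O[C@@H]1C[C@@]2(C)OC(=CC2)/C(C)=C\[C@@H](O[Si](C)(C)C(C)(C)C)[C@@H]1[C@H](C)CO[Si](C)(C)C(C)(C)C
F3 | step 13 | 8S epimer of 19 | O[C@H]1C[C@@]2(C)OC(=CC2S(=O)(=O)c3ccccc3)/C(C)=C\[C@@H](O[Si](C)(C)C(C)(C)C)[C@@H]1[C@H](C)CO[Si](C)(C)C(C)(C)C
F4 | step 13 | 8S epimer of 20 | O[C@H]1C[C@@]2(C)OC(=CC2=O)/C(C)=C\[C@@H](O[Si](C)(C)C(C)(C)C)[C@@H]1[C@H](C)CO[Si](C)(C)C(C)(C)C
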